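The cyclopentenone ring (C1–C5) is opened at C3–C4: the ring ketone C3 and the methyl-bearing enone carbon C4 are both carbonyl carbons, an aldehyde on a two-carbon arm at C1 and an acetyl group on C5 of a cycloheptane that already carries the C7, C8 and C10 substituents and both esters. An N-heterocyclic carbene turns the aldehyde into an acyl anion that adds to the ketone, forming C3–C4, the five-membered ring and the C4 carbinol in one operation; loss of water then gives the C4=C5 enone. The keto aldehyde is reached by Evans aldol, ring-closing metathesis to a 1-acetylcycloheptene and conjugate allylation.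

Key step: step 13

Remark: guaiane numbering (C1–C15) labels the atoms of every intermediate; C5 of 18–20 is epimerisable and drawn trans to the C1 arm, and the C4 and C5 configurations drawn for 21 and 22 are the expected ones, both centres becoming sp2 in step 14.

Step 1
Reactants: 1 (S,E)-pent-3-en-2-ol
Product: 2 ethyl (S,E)-3-methylhex-4-enoate
Conditions: MeC(OEt)3 (5 equiv), EtCO2H (5 mol %), 140 °C, EtOH distilled off
Reagents that add atoms: triethyl orthoacetate, CC(OCC)(OCC)OCC
Why: Johnson–Claisen rearrangement through a chair transition state with the carbinol methyl equatorial relays the C–O stereocentre suprafacially into the new C–C bond, which sets C10 as (S) and leaves an (E)-propenyl group for the later metathesis.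

Step 2
Reactants: 2 ethyl (S,E)-3-methylhex-4-enoate
Product: 3 (S,E)-3-methylhex-4-enal
Conditions: i-Bu2AlH (1.05 equiv), CH2Cl2, −78 °C; aq. potassium sodium tartrate work-up
Reagents that add atoms: none
Why: Partial reduction of the ester with the aluminium hydride at −78 °C stops at the aldehyde oxidation level after work-up, and the β-stereocentre C10 is not enolisable.

Step 3
Reactants: 4 4-bromopent-4-enoic acid; 5 (S)-4-benzyl-1,3-oxazolidin-2-one
Product: 7 (S)-4-benzyl-3-(4-bromopent-4-enoyl)-1,3-oxazolidin-2-one, via mixed pivalic anhydride 6 (not isolated)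
Conditions: t-BuCOCl, Et3N, THF, −20 °C; then 5, LiCl, 23 °C
Reagents that add atoms: none
Why: N-Acylation of the oxazolidinone by a mixed anhydride (LiCl and amine base make the carbamate nitrogen nucleophilic enough) takes place at the less hindered acyl carbon, and the vinyl bromide is a spectator.

Step 4
Reactants: 7 (S)-4-benzyl-3-(4-bromopent-4-enoyl)-1,3-oxazolidin-2-one; 3 (S,E)-3-methylhex-4-enal
Product: 9 (S)-4-benzyl-3-[(2S,3R,5S,E)-2-(2-bromoprop-2-en-1-yl)-3-hydroxy-5-methyloct-6-enoyl]-1,3-oxazolidin-2-one, via (Z)-dibutylboron enolate 8 (not isolated)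
Conditions: Bu2BOTf (1.2 equiv), Et3N (1.4 equiv), CH2Cl2, −78 to 0 °C; then 3, −78 to 0 °C; pH 7 buffer, MeOH, 30% H2O2, 0 °C
Reagents that add atoms: none
Why: Evans syn aldol reaction, in which the (Z)-boron enolate reacts through a closed Zimmerman–Traxler chair on the enolate face remote from the benzyl group, so that C7 (S) and C8 (R) are set together under auxiliary control, independently of the remote C10 centre.

Step 5
Reactants: 9 aldol adduct (imide)
Product: 10 methyl (2S,3R,5S,E)-2-(2-bromoprop-2-en-1-yl)-3-hydroxy-5-methyloct-6-enoate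
Conditions: NaOMe (1.1 equiv), MeOH, CH2Cl2, 0 °C, 15 min; then AcOH (1.1 equiv)
Reagents that add atoms: sodium methoxide, [Na+].[O-]C
Why: Transesterification, in which methoxide attacks the more electrophilic exocyclic imide carbonyl and expels the oxazolidinone anion, the short exposure at 0 °C being meant to forestall retro-aldol cleavage and epimerisation at C7.

Step 6
Reactants: 10 methyl ester
Product: 11 (3S,4R,6S,E)-3-(2-bromoprop-2-en-1-yl)-2,6-dimethylnon-7-ene-2,4-diol
Conditions: MeMgBr (5 equiv), THF, −20 to 0 °C; aqueous work-up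
Reagents that add atoms: methylmagnesium bromide, C[Mg]Br
Why: Double Grignard addition of MeMgBr to the methyl ester builds the C11 dimethyl carbinol without touching any stereocentre, the vinyl bromide and the alkene being inert to the reagent.

Step 7
Reactants: 11 diol
Product: 12 (3S,4R,6S,E)-3-(2-bromoprop-2-en-1-yl)-2-hydroxy-2,6-dimethylnon-7-en-4-yl propanoate
Conditions: (EtCO)2O (1.2 equiv), Et3N, DMAP (5 mol %), CH2Cl2, 0 °C
Reagents that add atoms: propanoic anhydride, CCC(=O)OC(=O)CC
Why: Nucleophilic catalysis by DMAP acylates the secondary C8 hydroxyl much faster than the hindered tertiary C11 hydroxyl, which places the propanoate selectively.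

Step 8
Reactants: 12 hydroxy propanoate
Product: 13 (3S,4R,6S,E)-2-acetoxy-3-(2-bromoprop-2-en-1-yl)-2,6-dimethylnon-7-en-4-yl propanoate
Conditions: Ac2O (3 equiv), Sc(OTf)3 (2 mol %), MeCN, −20 °C
Reagents that add atoms: acetic anhydride, CC(=O)OC(C)=O
Why: Lewis acid catalysed acylation (Sc(OTf)3 activates the anhydride) esterifies tertiary alcohols at −20 °C, quickly enough to outpace migration of the propanoyl group from O8 to O11 and cold enough to avoid ionisation at C11.

Step 9
Reactants: 13 bromo diester
Product: 15 (3S,4R,6S,E)-2-acetoxy-2,6-dimethyl-3-(2-methylidene-3-oxobutyl)non-7-en-4-yl propanoate, via 2-ethoxy diene 14 (not isolated)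
Conditions: Bu3SnC(OEt)=CH2 (1.3 equiv), Pd(PPh3)4 (5 mol %), toluene, 100 °C; then 1 M HCl, THF, 0 °C, 15 min
Reagents that add atoms: tributyl(1-ethoxyvinyl)stannane, CCCC[Sn](CCCC)(CCCC)C(=C)OCC; water, O
Why: Stille coupling of the 2-bromoalkene with the 1-ethoxyvinyl stannane and mild acid hydrolysis of the resulting enol ether install the acetyl group (C4 and C15) on C5 while keeping the exocyclic methylene needed for ring closure, and the tertiary acetate should tolerate brief cold dilute acid.

Step 10
Reactants: 15 α-methylene ketone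
Product: 16 (1R,2S,6S)-4-acetyl-2-(2-acetoxypropan-2-yl)-6-methylcyclohept-4-en-1-yl propanoate
Conditions: second-generation Grubbs catalyst (5 mol %), CH2Cl2 (0.003 M), 40 °C
Reagents that add atoms: none
Why: Ring-closing metathesis joins C1 and C5 with loss of propene, the ruthenium carbene loading at the propenyl group and closing onto the 1,1-disubstituted enone alkene as in known closures onto methacrylate-type alkenes, which gives the conjugated seven-membered enone.

Step 11
Reactants: 16 1-acetylcycloheptene
Product: 18 (1R,2S,4R,5R,6S)-4-acetyl-2-(2-acetoxypropan-2-yl)-6-methyl-5-(prop-2-en-1-yl)cycloheptyl propanoate, via trimethylsilyl enol ether 17 (not isolated)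
Conditions: CH2=CHCH2MgBr (1.5 equiv), CuBr·SMe2 (1.5 equiv), Me3SiCl (3 equiv), THF, −78 °C; then 1 M HCl, THF, 0 °C; then DBU (0.2 equiv), CH2Cl2, 23 °C
Reagents that add atoms: allylmagnesium bromide, C=CC[Mg]Br
Why: Chlorosilane-accelerated conjugate addition of an allylcopper reagent (chosen over a strong Lewis acid, which would ionise the tertiary acetate) should deliver the allyl group to C1 from the α face, anti to the adjacent C10 methyl and to the β-oriented C7 and C8 substituents, and brief amidine treatment equilibrates the epimerisable C5 to the trans ketone.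

Step 12
Reactants: 18 allyl ketone
Product: 20 (1R,2S,4R,5R,6S)-4-acetyl-2-(2-acetoxypropan-2-yl)-6-methyl-5-(2-oxoethyl)cycloheptyl propanoate, via ozonide 19 (not isolated)
Conditions: O3, CH2Cl2, −78 °C; then PPh3, −78 to 23 °C
Reagents that add atoms: ozone, [O-][O+]=O
Why: Ozonolysis with reductive work-up cleaves the only alkene to the C3 aldehyde under neutral conditions that leave the esters, the ketone and the stereocentres untouched.

Step 13
Reactants: 20 keto aldehyde
Product: 21 (3R,3aR,5S,6R,8S,8aR)-5-(2-acetoxypropan-2-yl)-3-hydroxy-3,8-dimethyl-2-oxodecahydroazulen-6-yl propanoate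
Conditions: 2-(pentafluorophenyl)-6,7-dihydro-5H-pyrrolo[2,1-c][1,2,4]triazol-2-ium tetrafluoroborate (15 mol %), Et3N (15 mol %), CH2Cl2 (0.05 M), 23 °C
Reagents that add atoms: none
Why: The carbene freed from the triazolium salt adds to the unhindered aldehyde C3, proton transfer gives the Breslow intermediate (an acyl anion equivalent), its carbon attacks the acetyl carbonyl C4, and proton transfer with loss of the carbene releases the α-hydroxy ketone. The closest known reaction type is the carbene-catalysed intramolecular crossed aldehyde–ketone benzoin cyclisation of 1,5-keto aldehydes to 2-hydroxycyclopentanones. The ring C1–C2–C3–C4–C5 closes in the 5-exo-trig mode. The new C4 stereocentre is set by an envelope transition state on the trans-disposed arms that places the acetyl methyl pseudo-equatorial and the forming hydroxyl pseudo-axial (β, anti to H5), although either epimer is usable. The step needs chemoselectivity for acyl anion addition over aldol chemistry, and the substrate helps because only the primary aldehyde is open to the carbene, the aldehyde enolate could reach the ketone only through a four-membered ring, and the one feasible aldol (C15 enolate onto C3) is held back by the weak amine base at room temperature.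

Step 14
Reactants: 21 α-hydroxy ketone
Product: 23 (5S,6R,8S,8aR)-5-(2-acetoxypropan-2-yl)-3,8-dimethyl-2-oxo-1,2,4,5,6,7,8,8a-octahydroazulen-6-yl propanoate (target), via chlorosulfite 22 (not isolated)
Conditions: SOCl2 (1.5 equiv), pyridine, CH2Cl2, −10 to 0 °C
Reagents that add atoms: none
Why: Dehydration of the tertiary α-hydroxy ketone through its chlorosulfite, in which pyridine-mediated anti elimination removes H5, trans to the leaving group, to give the more substituted conjugated C4=C5 alkene, which erases the C4 and C5 stereocentres and leaves C1 unchanged.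

Compound list
1 | (S,E)-pent-3-en-2-ol | C/C=C/[C@H](C)O | starting material
2 | ethyl (S,E)-3-methylhex-4-enoate | CCOC(=O)C[C@H](C)/C=C/C | intermediate
3 | (S,E)-3-methylhex-4-enal | O=CC[C@H](C)/C=C/C | intermediate
4 | 4-bromopent-4-enoic acid | OC(=O)CCC(Br)=C | starting material
5 | (S)-4-benzyl-1,3-oxazolidin-2-one | O=C1OC[C@H](Cc2ccccc2)N1 | starting material
6 | 4-bromopent-4-enoic pivalic anhydride (not isolated) | CC(C)(C)C(=O)OC(=O)CCC(Br)=C | intermediate
7 | (S)-4-benzyl-3-(4-bromopent-4-enoyl)-1,3-oxazolidin-2-one | O=C1OC[C@H](Cc2ccccc2)N1C(=O)CCC(Br)=C | intermediate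
8 | (Z)-dibutylboron enolate of 7 (not isolated) | O=C1OC[C@H](Cc2ccccc2)N1/C(OB(CCCC)CCCC)=C/CC(Br)=C | intermediate
9 | (S)-4-benzyl-3-[(2S,3R,5S,E)-2-(2-bromoprop-2-en-1-yl)-3-hydroxy-5-methyloct-6-enoyl]-1,3-oxazolidin-2-one | O=C1OC[C@H](Cc2ccccc2)N1C(=O)[C@@H](CC(Br)=C)[C@H](O)C[C@H](C)/C=C/C | intermediate
10 | methyl (2S,3R,5S,E)-2-(2-bromoprop-2-en-1-yl)-3-hydroxy-5-methyloct-6-enoate | COC(=O)[C@@H](CC(Br)=C)[C@H](O)C[C@H](C)/C=C/C | intermediate
11 | (3S,4R,6S,E)-3-(2-bromoprop-2-en-1-yl)-2,6-dimethylnon-7-ene-2,4-diol | CC(C)(O)[C@@H](CC(Br)=C)[C@H](O)C[C@H](C)/C=C/C | intermediate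
12 | (3S,4R,6S,E)-3-(2-bromoprop-2-en-1-yl)-2-hydroxy-2,6-dimethylnon-7-en-4-yl propanoate | CC(C)(O)[C@@H](CC(Br)=C)[C@H](OC(=O)CC)C[C@H](C)/C=C/C | intermediate
13 | (3S,4R,6S,E)-2-acetoxy-3-(2-bromoprop-2-en-1-yl)-2,6-dimethylnon-7-en-4-yl propanoate | CC(=O)OC(C)(C)[C@@H](CC(Br)=C)[C@H](OC(=O)CC)C[C@H](C)/C=C/C | intermediate
14 | (3S,4R,6S,E)-2-acetoxy-3-(3-ethoxy-2-methylidenebut-3-en-1-yl)-2,6-dimethylnon-7-en-4-yl propanoate (not isolated) | CC(=O)OC(C)(C)[C@@H](CC(=C)C(=C)OCC)[C@H](OC(=O)CC)C[C@H](C)/C=C/C | intermediate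
15 | (3S,4R,6S,E)-2-acetoxy-2,6-dimethyl-3-(2-methylidene-3-oxobutyl)non-7-en-4-yl propanoate | CC(=O)OC(C)(C)[C@@H](CC(=C)C(C)=O)[C@H](OC(=O)CC)C[C@H](C)/C=C/C | intermediate
16 | (1R,2S,6S)-4-acetyl-2-(2-acetoxypropan-2-yl)-6-methylcyclohept-4-en-1-yl propanoate | CCC(=O)O[C@@H]1C[C@H](C)C=C(C(C)=O)C[C@@H]1C(C)(C)OC(C)=O | intermediate
17 | trimethylsilyl enol ether of 18 (C4=C5, not isolated) | CCC(=O)O[C@@H]1C[C@H](C)[C@@H](CC=C)C(=C(C)O[Si](C)(C)C)C[C@@H]1C(C)(C)OC(C)=O | intermediate
18 | (1R,2S,4R,5R,6S)-4-acetyl-2-(2-acetoxypropan-2-yl)-6-methyl-5-(prop-2-en-1-yl)cycloheptyl propanoate | CCC(=O)O[C@@H]1C[C@H](C)[C@@H](CC=C)[C@H](C(C)=O)C[C@@H]1C(C)(C)OC(C)=O | intermediate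
19 | 1,2,4-trioxolane (ozonide) of 18 (not isolated, trioxolane carbon unassigned) | CCC(=O)O[C@@H]1C[C@H](C)[C@@H](CC2OOCO2)[C@H](C(C)=O)C[C@@H]1C(C)(C)OC(C)=O | intermediate
20 | (1R,2S,4R,5R,6S)-4-acetyl-2-(2-acetoxypropan-2-yl)-6-methyl-5-(2-oxoethyl)cycloheptyl propanoate | CCC(=O)O[C@@H]1C[C@H](C)[C@@H](CC=O)[C@H](C(C)=O)C[C@@H]1C(C)(C)OC(C)=O | intermediate
21 | (3R,3aR,5S,6R,8S,8aR)-5-(2-acetoxypropan-2-yl)-3-hydroxy-3,8-dimethyl-2-oxodecahydroazulen-6-yl propanoate | CCC(=O)O[C@@H]1C[C@H](C)[C@H]2CC(=O)[C@](C)(O)[C@@H]2C[C@@H]1C(C)(C)OC(C)=O | intermediate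
22 | chlorosulfite of 21 at O4 (not isolated, sulfur unassigned) | CCC(=O)O[C@@H]1C[C@H](C)[C@H]2CC(=O)[C@](C)(OS(Cl)=O)[C@@H]2C[C@@H]1C(C)(C)OC(C)=O | intermediate
23 | (5S,6R,8S,8aR)-5-(2-acetoxypropan-2-yl)-3,8-dimethyl-2-oxo-1,2,4,5,6,7,8,8a-octahydroazulen-6-yl propanoate | CCC(=O)O[C@@H]1C[C@H](C)[C@H]2CC(=O)C(C)=C2C[C@@H]1C(C)(C)OC(C)=O | target

Total step count: 14. Longest linear sequence: 13 steps (steps 1, 2 and 4–14; step 3 is the side branch).

Steps most likely to fail:

Step 13. Enolisation of the methyl ketone and intramolecular aldol condensation onto the aldehyde (six-membered ring) could outrun carbene addition, or the acyl anion could add too slowly to the hindered ketone. The fallback forms the same C3–C4 bond reductively. It sets out from keto aldehyde 20: SmI2 (2.5 equiv) in THF with t-BuOH at −78 °C should effect ketyl–carbonyl (pinacol) cyclisation to the cis-3,4-dihydroxyguaiane diester F1. Oxidation of its secondary C3 hydroxyl with Dess–Martin periodinane (NaHCO3, CH2Cl2) should then give the α-hydroxy ketone and rejoin the route at 21; either C4 epimer is carried into step 14.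

Step 11. Competing 1,2-addition of the allyl organometallic to the ketone, or attack on the esters, could erode the conjugate allylation. The fallback uses a softer vinyl nucleophile and makes the aldehyde by hydroboration instead of ozonolysis. It sets out from enone 16: CH2=CHMgBr with CuI in THF at −78 °C should give the C1-vinyl ketone F2. Hydroboration with 9-borabicyclo[3.3.1]nonane and oxidation with NaBO3 should give the primary alcohol F3; any ketone reduced alongside is reoxidised in the next operation. Dess–Martin oxidation should then deliver keto aldehyde 20, where the route is rejoined (steps 11 and 12 are bypassed).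

Step 14. If H5 is not anti-periplanar to the leaving group (as in a C4- or C5-epimeric ketol), elimination would run toward the C15 methyl and the double bond would end up exocyclic. The fallback accepts that regiochemistry and corrects it afterwards. It sets out from ketol 21: the Burgess reagent (toluene, 60 °C, syn elimination) should give the exocyclic 4(15)-enone F4, and RhCl3·3H2O in EtOH at 70 °C should move the double bond by hydride addition–elimination into the tetrasubstituted conjugated position, arriving at target 23.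

Further compounds
F1 | step 13 | cis-3,4-dihydroxyguaiane diester (3-hydroxy analogue of 21, both hydroxyls β) | CCC(=O)O[C@@H]1C[C@H](C)[C@H]2C[C@H](O)[C@](C)(O)[C@@H]2C[C@@H]1C(C)(C)OC(C)=O
F2 | step 11 | (1R,2S,4R,5R,6S)-4-acetyl-2-(2-acetoxypropan-2-yl)-5-ethenyl-6-methylcycloheptyl propanoate | CCC(=O)O[C@@H]1C[C@H](C)[C@@H](C=C)[C@H](C(C)=O)C[C@@H]1C(C)(C)OC(C)=O
F3 | step 11 | (1R,2S,4R,5R,6S)-4-acetyl-2-(2-acetoxypropan-2-yl)-5-(2-hydroxyethyl)-6-methylcycloheptyl propanoate | CCC(=O)O[C@@H]1C[C@H](C)[C@@H](CCO)[C@H](C(C)=O)C[C@@H]1C(C)(C)OC(C)=O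
F4 | step 14 | exocyclic enone, 4(15)-ene isomer of 23 with H5 retained | CCC(=O)O[C@@H]1C[C@H](C)[C@H]2CC(=O)C(=C)[C@@H]2C[C@@H]1C(C)(C)OC(C)=O
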